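**Retrosynthetic overview**
1. C3, the lactol carbon and only stereocentre, is set last. A lipase dynamic kinetic acetylation acts on the ring–chain-labile racemic lactol, and a lipase de-acetylation follows that never touches the C3–O bond.
2. The C6–C1′ bond comes from Heck arylation/isomerisation of (E)-tetradeca-1,4-dien-3-ol with a 6-iodophthalide. This installs the whole enone chain at its final oxidation level.
3. C7a–C1 and C3a–C3 are cut together: aryne C3a≡C7a + vinylmagnesium bromide (masked formyl anion) + CO2. This runs in the same flask in which the C4 formyl carbon has just been attached to 1-fluoro-3,5-dimethoxybenzene and masked as its DMF adduct.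
4. Ring order: the benzene ring is bought. The five-membered lactol (furanone) ring is the only ring formed, by closure of the C7a carboxyl on the C3 aldehyde once the vinyl group is ozonised.
5. Enabling feature: the adjacent fusion carbons C3a and C7a of the benzene ring differ in their relation to ring oxygens O5 and O7. C7a is ortho to C7–O and para to C5–O; C3a is meta to both. A C3a≡C7a aryne is therefore polarised by the C7–O bond, so the nucleophile goes to C3a and the carbanion to C7a. In the symmetric fluoroarene, C4 and C7a are the two equivalent C–H sites flanked by F and OMe.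

Key step: step 1

Assumption: the C3 lactol of a 3-hydroxyphthalide epimerises by ring–chain tautomerism in basic or protic media. The route uses this lability in step 7 and treats free (3R)-15 as configurationally persistent only in cold, base-free, aprotic media; step 8, isolation and storage are specified accordingly.

**Step 1**
Reactants: 1 1-fluoro-3,5-dimethoxybenzene
Product: 5 3-formyl-4,6-dimethoxy-2-vinylbenzoic acid, via amino alkoxide 2 (not isolated), via aryne 3 (not isolated), via arylmagnesium bromide 4 (not isolated)
Conditions: n-BuLi (1.05 equiv), THF, −78 °C; DMF (1.0 equiv), −78 °C; n-BuLi (1.2 equiv), −78 °C; CH2=CHMgBr (3 equiv), −78 °C → rt; CO2 (g), 0 °C; 1 M HCl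
Reagents that add atoms: N,N-dimethylformamide, CN(C)C=O; vinylmagnesium bromide, C=C[Mg]Br; carbon dioxide, O=C=O
Why: Ortho-lithiation of 1 at one of its two equivalent, most acidic C–H bonds (flanked by F and OMe) and addition to DMF give the tetrahedral amino alkoxide 2, which masks the future C4 formyl group in situ; a second ortho-lithiation at the remaining F/OMe-flanked C–H and loss of LiF on warming give aryne 3, vinylmagnesium bromide adds to it (carbomagnesiation), and the arylmagnesium 4 born on the neighbouring carbon is carboxylated by CO2, so the C3a–C3 and C7a–C1 bonds form in one operation. The closest known reaction type is the multicomponent aryne coupling in which a 3,5-dialkoxybenzyne made from the fluoroarene with n-BuLi takes up a Grignard reagent and then CO2, combined with the established in situ protection of aryl aldehydes as lithium α-amino alkoxides. Polarity is reversed twice: C3a, meta to both ring oxygens and beyond the reach of electrophilic substitution, becomes the electrophile, and the lactol carbon, an electrophilic formyl carbon in the target, arrives as a nucleophile (vinyl as masked formyl anion, its extra CH2 being removed in step 2). The selectivity needed is regiochemical: the C7–O bond beside one aryne terminus polarises and distorts the triple bond so that the nucleophile enters at the remote terminus C3a and the carbanion is left at C7a next to the oxygen, and the lithium alkoxide on the other flank can pre-coordinate magnesium and deliver the vinyl group to the same carbon. No ring is closed and no lasting stereocentre is formed here (the hemiaminal carbon of 2–4 is racemic and is lost on acidic work-up); the lactol ring closes in step 2 and C3 is set in step 7.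

**Step 2**
Reactants: 5 3-formyl-4,6-dimethoxy-2-vinylbenzoic acid
Product: 7 (±)-3,5,7-trimethoxy-1-oxo-1,3-dihydroisobenzofuran-4-carbaldehyde, via lactol 6 (not isolated)
Conditions: O3, CH2Cl2–MeOH, −78 °C; Me2S, → rt; then TsOH·H2O (cat.), MeOH, 40 °C
Reagents that add atoms: ozone, [O-][O+]=O; methanol, CO
Why: Criegee ozonolysis of the styrene C=C with reductive work-up unmasks the C3 aldehyde, the neighbouring carboxyl captures it at once (5-exo-trig ring–chain closure of a 2-formylbenzoic acid) to give racemic lactol 6, and acid-catalysed pseudo-ester formation in methanol masks this pseudo-acid for the following steps, while the push–pull C4 aldehyde should stay free without a dehydrating agent.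

**Step 3**
Reactants: 7 (±)-3,5,7-trimethoxy-1-oxo-1,3-dihydroisobenzofuran-4-carbaldehyde
Product: 8 (±)-6-iodo-3,5,7-trimethoxy-1-oxo-1,3-dihydroisobenzofuran-4-carbaldehyde
Conditions: I2, CF3CO2Ag, CH2Cl2, 0 °C → rt, dark
Reagents that add atoms: iodine, II
Why: Electrophilic aromatic iodination by the acyl hypoiodite formed in situ can take only C6, the sole remaining ring C–H, which is ortho to both methoxy groups and meta to both acyl groups, so all directing effects converge.

**Step 4**
Reactants: 9 (E)-dodec-2-enal
Product: 10 (±)-(E)-tetradeca-1,4-dien-3-ol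
Conditions: CH2=CHMgBr, THF, −78 → 0 °C; sat. aq. NH4Cl
Reagents that add atoms: vinylmagnesium bromide, C=C[Mg]Br
Why: Grignard 1,2-addition to the enal gives the bis-allylic alcohol with the (E)-alkene untouched, and the new carbinol centre needs no control because step 5 destroys it.

**Step 5**
Reactants: 8 (±)-6-iodo-3,5,7-trimethoxy-1-oxo-1,3-dihydroisobenzofuran-4-carbaldehyde; 10 (±)-(E)-tetradeca-1,4-dien-3-ol
Product: 11 (±)-3,5,7-trimethoxy-1-oxo-6-[(E)-3-oxotetradec-4-en-1-yl]-1,3-dihydroisobenzofuran-4-carbaldehyde
Conditions: Pd(OAc)2 (10 mol %), n-Bu4NCl, NaHCO3, DMF, 60 °C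
Reagents that add atoms: none
Why: In this Heck reaction of an aryl iodide with a secondary allylic alcohol, aryl-palladium adds to the unhindered terminal vinyl group, β-hydride elimination toward the carbinol C–H gives the enol and hence the ketone, and the internal (E)-alkene stays a spectator, so the ArCH2CH2C(=O)CH=CH unit arises directly at its final oxidation level.

**Step 6**
Reactants: 11 (±)-3,5,7-trimethoxy-1-oxo-6-[(E)-3-oxotetradec-4-en-1-yl]-1,3-dihydroisobenzofuran-4-carbaldehyde
Product: 12 (±)-3,5,7-trihydroxy-1-oxo-6-[(E)-3-oxotetradec-4-en-1-yl]-1,3-dihydroisobenzofuran-4-carbaldehyde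
Conditions: BCl3 (excess), CH2Cl2, −78 → 0 °C; then H2O–THF, 0 °C
Reagents that add atoms: water, O
Why: In this chelation-assisted ether cleavage each aryl methyl ether lies ortho to a carbonyl group (O7 to the lactone C1=O, O5 to the C4 formyl group) and is cleaved through a six-membered boron chelate at low temperature, the C3 methoxy group is exchanged for chloride and then for hydroxyl on aqueous work-up, and the enone is only complexed reversibly.

**Step 7**
Reactants: 12 (±)-3,5,7-trihydroxy-1-oxo-6-[(E)-3-oxotetradec-4-en-1-yl]-1,3-dihydroisobenzofuran-4-carbaldehyde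
Product: 14 (3R)-3-acetoxy-5,7-dihydroxy-1-oxo-6-[(E)-3-oxotetradec-4-en-1-yl]-1,3-dihydroisobenzofuran-4-carbaldehyde, via open-chain tautomer 13 (not isolated)
Conditions: immobilised Burkholderia cepacia lipase, isopropenyl acetate, Et3N (5 mol %), toluene, 30 °C
Reagents that add atoms: isopropenyl acetate, CC(=C)OC(C)=O
Why: In this lipase-catalysed dynamic kinetic resolution, of the type known for γ-hydroxybutenolide pseudo-acid lactols, the enantiomers of 12 interconvert through achiral 13 while the serine hydrolase acetylates only the enantiomer that fits the empirical size rule for secondary alcohols (large benzo side, small ring-oxygen side, the sense found for (R)-indan-1-ol, which is 3R here), so the whole mixture should funnel into (3R)-14, and the two phenols, di-ortho-substituted and hydrogen-bonded to C1=O and to the formyl group, should not be accepted as nucleophiles.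

**Step 8**
Reactants: 14 (3R)-3-acetoxy-5,7-dihydroxy-1-oxo-6-[(E)-3-oxotetradec-4-en-1-yl]-1,3-dihydroisobenzofuran-4-carbaldehyde
Product: 15 (3R)-3,5,7-trihydroxy-1-oxo-6-[(E)-3-oxotetradec-4-en-1-yl]-1,3-dihydroisobenzofuran-4-carbaldehyde
Conditions: immobilised Burkholderia cepacia lipase, n-BuOH (5 equiv), MTBE, 0–4 °C; filtration, evaporation in the cold
Reagents that add atoms: none
Why: Lipase-catalysed alcoholysis breaks the acetyl C–O bond and not the C3–O bond, so the configuration is retained, the same enzyme prefers the same (3R) enantiomer so any minor enantiomer stays behind as its acetate, and the absence of base and water at low temperature should keep ring opening of the released lactol slow.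

**Compound list**
1 | 1-fluoro-3,5-dimethoxybenzene | COc1cc(F)cc(OC)c1 | starting material
2 | lithium (dimethylamino)(2-fluoro-4,6-dimethoxyphenyl)methanolate (racemic) | [Li]OC(N(C)C)c1c(F)cc(OC)cc1OC | intermediate
3 | lithium (dimethylamino)(2,3-didehydro-4,6-dimethoxyphenyl)methanolate (aryne, racemic) | [Li]OC(N(C)C)C1=C(OC)C=C(OC)C#C1 | intermediate
4 | bromo{3-[(dimethylamino)(lithiooxy)methyl]-4,6-dimethoxy-2-vinylphenyl}magnesium (racemic) | [Li]OC(N(C)C)c1c(C=C)c([Mg]Br)c(OC)cc1OC | intermediate
5 | 3-formyl-4,6-dimethoxy-2-vinylbenzoic acid | C=Cc1c(C=O)c(OC)cc(OC)c1C(=O)O | intermediate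
6 | (±)-3-hydroxy-5,7-dimethoxy-1-oxo-1,3-dihydroisobenzofuran-4-carbaldehyde | O=Cc1c(OC)cc(OC)c2C(=O)OC(O)c12 | intermediate
7 | (±)-3,5,7-trimethoxy-1-oxo-1,3-dihydroisobenzofuran-4-carbaldehyde | O=Cc1c(OC)cc(OC)c2C(=O)OC(OC)c12 | intermediate
8 | (±)-6-iodo-3,5,7-trimethoxy-1-oxo-1,3-dihydroisobenzofuran-4-carbaldehyde | O=Cc1c(OC)c(I)c(OC)c2C(=O)OC(OC)c12 | intermediate
9 | (E)-dodec-2-enal | CCCCCCCCC/C=C/C=O | starting material
10 | (±)-(E)-tetradeca-1,4-dien-3-ol | CCCCCCCCC/C=C/C(O)C=C | intermediate
11 | (±)-3,5,7-trimethoxy-1-oxo-6-[(E)-3-oxotetradec-4-en-1-yl]-1,3-dihydroisobenzofuran-4-carbaldehyde | CCCCCCCCC/C=C/C(=O)CCc1c(OC)c(C=O)c2c(c1OC)C(=O)OC2OC | intermediate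
12 | (±)-3,5,7-trihydroxy-1-oxo-6-[(E)-3-oxotetradec-4-en-1-yl]-1,3-dihydroisobenzofuran-4-carbaldehyde | CCCCCCCCC/C=C/C(=O)CCc1c(O)c(C=O)c2c(c1O)C(=O)OC2O | intermediate
13 | 2,3-diformyl-4,6-dihydroxy-5-[(E)-3-oxotetradec-4-en-1-yl]benzoic acid (open-chain tautomer) | CCCCCCCCC/C=C/C(=O)CCc1c(O)c(C=O)c(C=O)c(C(=O)O)c1O | intermediate
14 | (3R)-3-acetoxy-5,7-dihydroxy-1-oxo-6-[(E)-3-oxotetradec-4-en-1-yl]-1,3-dihydroisobenzofuran-4-carbaldehyde | CCCCCCCCC/C=C/C(=O)CCc1c(O)c(C=O)c2c(c1O)C(=O)O[C@H]2OC(C)=O | intermediate
15 | (3R)-3,5,7-trihydroxy-1-oxo-6-[(E)-3-oxotetradec-4-en-1-yl]-1,3-dihydroisobenzofuran-4-carbaldehyde | CCCCCCCCC/C=C/C(=O)CCc1c(O)c(C=O)c2c(c1O)C(=O)O[C@H]2O | target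

Total step count: 8. Longest linear sequence: 7 (steps 1, 2, 3, 5, 6, 7, 8).

**Steps most likely to fail**

Step 8. The risk is racemisation of the released lactol by ring opening on the enzyme support or during isolation. Slow turnover next to the peri formyl group is a second risk. The fallback sets out from racemic 12 and comes back at 15. The enantiomers are separated physically by preparative chiral-phase supercritical-fluid chromatography at sub-ambient temperature with a slightly acidified modifier. The unwanted enantiomer is re-equilibrated with catalytic Et3N through 13 and re-injected. This replaces the enzymatic lock–unlock pair by a separation–racemisation cycle and makes no new compound.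

Step 1. The risks are collapse of the in situ amino alkoxide on warming, incomplete second lithiation of the anionic intermediate, and capture of the aryne by aryllithium instead of the Grignard reagent. The fallback sets out from 1 and comes back at 7. The formyl group is left out of the aryne flask and introduced afterwards by electrophilic substitution.
- n-BuLi, then vinylmagnesium bromide, then CO2 on 1 itself should give 2,4-dimethoxy-6-vinylbenzoic acid F1.
- Ozonolysis with Me2S work-up followed by MeOH/TsOH should give 3,5,7-trimethoxyisobenzofuran-1(3H)-one F2.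
- Rieche formylation (Cl2CHOMe, TiCl4, CH2Cl2, methanol quench) should then attack C4, the position para to O7 that is not flanked by two methoxy groups, to give 7.

Step 5. The risks are slow oxidative addition and insertion at the di-ortho-methoxy iodide, β-hydride elimination toward the benzylic side, and reductive loss of iodine. The fallback sets out from 10 and 8 and comes back at 11. The C6–C1′ bond is made by sp2–sp3 cross-coupling and the ketone by a separate oxidation.
- 9-BBN-H (2 equiv) should convert 10 chemoselectively at the terminal vinyl group (and at the OH) into (E)-1-(9-borabicyclo[3.3.1]nonan-9-yl)-3-[(9-borabicyclo[3.3.1]nonan-9-yl)oxy]tetradec-4-ene F3.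
- B-alkyl Suzuki–Miyaura coupling with 8 (Pd(dppf)Cl2, K3PO4, DMF–THF) should give 6-[(E)-3-hydroxytetradec-4-en-1-yl]-3,5,7-trimethoxy-1-oxo-1,3-dihydroisobenzofuran-4-carbaldehyde F4.
- MnO2 oxidation of the allylic alcohol should then give 11.

**Further compounds**
F0 | step 8 | none | none
F1 | step 1 | 2,4-dimethoxy-6-vinylbenzoic acid | C=Cc1cc(OC)cc(OC)c1C(=O)O
F2 | step 1 | (±)-3,5,7-trimethoxyisobenzofuran-1(3H)-one | COC1OC(=O)c2c(OC)cc(OC)cc12
F3 | step 5 | (E)-1-(9-borabicyclo[3.3.1]nonan-9-yl)-3-[(9-borabicyclo[3.3.1]nonan-9-yl)oxy]tetradec-4-ene (racemic) | CCCCCCCCC/C=C/C(CCB1C2CCCC1CCC2)OB1C2CCCC1CCC2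
F4 | step 5 | 6-[(E)-3-hydroxytetradec-4-en-1-yl]-3,5,7-trimethoxy-1-oxo-1,3-dihydroisobenzofuran-4-carbaldehyde (mixture of stereoisomers) | CCCCCCCCC/C=C/C(O)CCc1c(OC)c(C=O)c2c(c1OC)C(=O)OC2OC
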